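## Retrosynthetic overview

1. The last step is Si–O cleavage at C3'. Before it, benzene ring A of the aromatic half (C1–C4 with the C4 methyl, the two ether oxygens sitting on C2 and C3) is cut at C1–C10 and C4–C5. A 2-methylene-3-ethylidene-1,4-dioxane built on O3'/O4' of the quinoid half (21) adds to the BCDE 5(10)-en-6-one 11, whose C6 ketone activates C5=C10, and DDQ aromatises.
2. Diene 21 comes from tingenone: reagent-controlled hydroxylation at C4', crossed ketol condensation with 2-hydroxypentan-3-one (closes the dioxene with O3' on the methyl-bearing and O4' on the ethyl-bearing carbon), silylation, bromination–dehydrobromination.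
3. Enone 11 comes from tingenone by excision of C1–C4: exhaustive hydrogenation (sets 8α-H), 2,3-dione, bis(silyloxy)diene, Alder–Rickert extrusion of the C5=C10 alkene (C1–C4 leave as a phthalate), allylic oxidation at C6.
4. Ring order: rings B–E of both halves are taken intact from tingenone; the dioxene ring closes in step 9 and benzene ring A, which completes the benzodioxane, in step 12.
5. The C3' hemiketal oxygen is carried through the key step as its triethylsilyl ether. A 3'-H dioxane would be a β-aryloxy ketone open to retro-oxa-Michael cleavage, and its enolate could not be formed selectively beside two C21 ketones.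

Key step: step 12

Remark: tingenone (maytenin), a catalogue natural product, is taken as the purchased source of rings B–E of both halves; friedelane numbering is used, primed for the quinoid half.
Remark: the cis fusion at the exchangeable C3' hemiketal centre is assumed to be the thermodynamic one, as in the natural dimers that carry the same centre.

## Route

Step 1
Reactants: 1 tingenone
Product: 3 ring A perhydro 2,3,21-triol (8α-H), via 7,8-dihydrotingenol 2 (not isolated)
Conditions: H2 (100 bar), Pd/C, Rh/Al2O3, AcOH/i-PrOH, 25 °C then 80 °C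
Reagents that add atoms: none
Why: Pd-catalysed 1,6-hydrogenation of the quinone methide gives the catechol, the hindered C7=C8 bond is then saturated by way of Pd–H migration to the styrenic C6=C7 position with hydrogen reaching C8 from the α face opposite the C9 and C14 methyl groups (sets 8α-H), and Rh/Al2O3 perhydrogenates the catechol ring and reduces the C21 ketone (heterogeneous arene hydrogenation); the new centres at C2, C3, C4, C5, C10 and C21 are left uncontrolled because every one of them is erased by step 4.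

Step 2
Reactants: 3 ring A perhydro 2,3,21-triol
Product: 4 ring A saturated 2,3,21-trione
Conditions: DMSO, (CF3CO)2O, CH2Cl2, −78 °C; Et3N, −78 to 0 °C
Reagents that add atoms: none
Why: Activated-DMSO (Swern-type) oxidation with trifluoroacetic anhydride converts the vicinal diol into the 1,2-diketone without glycol cleavage and returns the C21 ketone, converging all alcohol epimers from step 1.

Step 3
Reactants: 4 ring A saturated 2,3,21-trione
Product: 5 2,3,21-tris(trimethylsilyloxy)-1,3,21(22)-triene
Conditions: LDA (4 equiv), Me3SiCl (6 equiv), THF, −78 °C (in situ quench)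
Reagents that add atoms: chlorotrimethylsilane, C[Si](C)(C)Cl
Why: Kinetic deprotonation with in situ silylation gives the only bis-enol ether the 2,3-dione can form (toward C1 and C4, a 2,3-bis(silyloxy)-1,3-diene with C5 and C10 sp3) and, at C21, the enol ether toward the less hindered C22 methylene so that C20 is not touched (silyl enol ether formation).

Step 4
Reactants: 5 2,3,21-tris(trimethylsilyloxy)-1,3,21(22)-triene, 6 dimethyl acetylenedicarboxylate
Product: 9 BCDE 5(10)-en-21-one, via cycloadduct 7 (not isolated), via silyl enol ether 8 (not isolated)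
Conditions: 6 (1.5 equiv), PhMe, 80 °C; then 190 °C (sealed tube); 1 M HCl, THF, 20 °C
Reagents that add atoms: none
Why: Diels–Alder addition of the alkyne across C1 and C4 at 80 °C, before 1,5-hydrogen shifts can move the diene, gives a bicyclo[2.2.2]octadiene that on stronger heating undergoes Alder–Rickert retro-[4+2] cleavage, aromatisation of the phthalate driving extrusion of the C5–C10 bridge as the ring B cis-alkene, and dilute acid then protonates the C21 enol ether at C22 to return the ketone.

Step 5
Reactants: 9 BCDE 5(10)-en-21-one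
Product: 10 BCDE 6-hydroxy-5(10)-en-21-one (C6 epimers)
Conditions: SeO2 (0.5 equiv), t-BuOOH, CH2Cl2, 20 °C
Reagents that add atoms: selenium dioxide, O=[Se]=O (oxygen turned over by tert-butyl hydroperoxide, CC(C)(C)OO)
Why: SeO2 allylic oxidation (ene reaction followed by 2,3-sigmatropic shift) can draw hydrogen only from C6, the single allylic C–H position because C9 is quaternary, and returns the double bond to C5=C10; the C6 configuration is immaterial.

Step 6
Reactants: 10 BCDE 6-hydroxy-5(10)-en-21-one
Product: 11 BCDE 5(10)-ene-6,21-dione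
Conditions: MnO2, CH2Cl2, 20 °C
Reagents that add atoms: none
Why: MnO2 oxidises the allylic alcohol selectively to the conjugated enone and leaves the saturated C21 ketone and its α-centre C20 alone (allylic alcohol oxidation).

Step 7
Reactants: 12 2-bromopentan-3-one
Product: 14 2-hydroxypentan-3-one, via formate ester 13 (not isolated)
Conditions: HCO2Na, MeOH, reflux
Reagents that add atoms: sodium formate, [Na+].[O-]C=O
Why: SN2 displacement of the α-bromo ketone by formate and methanolysis of the labile formate ester in the same flask give the racemic ketol under near-neutral conditions that do not shift the carbonyl to C2 (formate route to α-hydroxy ketones).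

Step 8
Reactants: 1 tingenone
Product: 16 4'β-hydroxy-2',3'-dione, via potassium enolate 15 (not isolated)
Conditions: KN(SiMe3)2 (1.05 equiv), THF, −78 °C; oxaziridine (1.3 equiv, the enantiomer that delivers 16), −78 to −40 °C; AcOH
Reagents that add atoms: [(8,8-dichlorocamphoryl)sulfonyl]oxaziridine (hand not drawn), CC1(C)C2CCC13CS(=O)(=O)N4OC34C2(Cl)Cl
Why: One equivalent of base removes only the acidic diosphenol proton (the C21 ketone stays un-enolised) and the N-sulfonyloxaziridine transfers oxygen to C4', the α-carbon of the extended enolate (Davis enolate hydroxylation); the nearly flat ring A/B offers little bias of its own at C4', so the face is set by the chiral reagent, its handedness being chosen for delivery to the face of the C9' methyl (β) once the sense of induction is established on the first run.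

Step 9
Reactants: 16 4'β-hydroxy-2',3'-dione, 14 2-hydroxypentan-3-one
Product: 18 dioxene hemiketal, via bis-hemiketal 17 (not isolated)
Conditions: 14 (5 equiv), CSA (10 mol%), 4 Å MS, benzene, 45 °C
Reagents that add atoms: none
Why: In this acid-catalysed crossed ketol condensation the secondary hydroxyl of 14 adds to the highly electrophilic C3' carbonyl, the C4' hydroxyl closes onto the ethyl ketone to a 2,5-dihydroxy-1,4-dioxane, and loss of water toward the CH(CH3) carbon gives the tetrasubstituted dioxene, so that O3' ends on the methyl-bearing and O4' on the ethyl-bearing carbon, while the exchangeable C3' hemiketal settles in the cis-fused form with both ring oxygens β and the free OH α, cis to the C4' methyl.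

Step 10
Reactants: 18 dioxene hemiketal
Product: 19 3'-O-triethylsilyl dioxene
Conditions: Et3SiOTf, 2,6-lutidine, CH2Cl2, −78 °C
Reagents that add atoms: triethylsilyl trifluoromethanesulfonate, CC[Si](CC)(CC)OS(=O)(=O)C(F)(F)F
Why: Silyl triflate with a hindered pyridine base silylates the tertiary hemiketal hydroxyl without free acid that would hydrolyse the dioxene, which freezes the C3' configuration and removes the alkoxide-triggered ring opening that a free hemiketal would suffer in step 11 (silyl ether formation).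

Step 11
Reactants: 19 3'-O-triethylsilyl dioxene
Product: 21 3'-O-triethylsilyl 2-methylene-3-[(Z)-ethylidene]-1,4-dioxane diene, via dibromide 20 (not isolated)
Conditions: Br2 (1.0 equiv), CH2Cl2, −78 °C; i-Pr2NEt (4 equiv), −78 to 0 °C; used at once
Reagents that add atoms: none
Why: Bromine adds at −78 °C to the enediol-ether double bond, by far the most electron-rich alkene present, and the two tertiary α-bromo ethers then lose HBr toward the only β-hydrogens available (the methyl and the ethyl CH2), giving the bis-exocyclic diene with the ethylidene methyl turned outward, cis to O4', to avoid the neighbouring methylene (bromination–dehydrobromination of an enol ether).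

Step 12
Reactants: 21 3'-O-triethylsilyl 2-methylene-3-[(Z)-ethylidene]-1,4-dioxane diene, 11 BCDE 5(10)-ene-6,21-dione
Product: 23 3'-O-triethylsilyl dimer, via cycloadduct 22 (not isolated)
Conditions: 11 (2.5 equiv), BHT, CH2Cl2, 15 kbar, 40 °C; then DDQ (2.2 equiv), PhMe, 20 °C
Reagents that add atoms: none
Why: The diene, held s-cis by the dioxane ring and raised in HOMO energy by its two oxygen atoms, adds in a concerted normal-demand [4+2] reaction to the C5=C10 bond of 11, which the C6 ketone polarises; 15 kbar compensates for the quaternary C9 next to C10 without any acid that would destroy the bis-enol ether. The closest known reaction type is the cycloaddition of 2,3-dimethylene-1,4-dioxanes and related bis-exocyclic dienes to enones followed by quinone dehydrogenation to 2,3-dihydro-1,4-benzodioxines. Ring A is closed by intermolecular [4+2] annulation onto ring B, forming C1–C10 and C4–C5 and a six-membered carbocycle fused to the dioxane and to ring B. The new centres C4, C5 and C10 of 22 need no control, because DDQ (added only once the diene is consumed, since it would itself add to the diene) removes the hydrogens at C1, C10, C4 and C5 by allylic hydride abstraction next to the enediol ether and makes all three trigonal. The selectivity required is regiochemical: the unsubstituted methylene terminus, which has the larger HOMO coefficient and the smaller steric demand, bonds to the β-carbon C10 and the methyl-bearing terminus to the α-carbon C5 (ortho rule), while the O–C3'/O–C4' connectivity was fixed when the dioxene was built in step 9. Chemoselectivity rests on 11 being a disubstituted cis-enone used in excess, whereas the only enone in 21 itself, C1'=C10', is fully substituted at its β-carbon.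

Step 13
Reactants: 23 3'-O-triethylsilyl dimer
Product: 24 CNP0106202.2
Conditions: HF·pyridine, THF, 0 °C
Reagents that add atoms: none
Why: Buffered fluoride cleaves the Si–O bond of the tertiary silyl ether without base that could open the hemiketal, and the C3' hydroxyl keeps the configuration (α, cis to the C4' methyl) fixed in steps 9 and 10 (desilylation).

## Compound list

1 | tingenone (3-hydroxy-2,21-dioxo quinone methide, 20β-methyl) | CC1=C(O)C(=O)C=C2C1=CC=C1[C@@]2(C)CC[C@@]2(C)[C@@H]3C[C@@H](C)C(=O)C[C@]3(C)CC[C@]12C | starting material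
2 | 7,8-dihydrotingenol (ring A catechol, 8α-H, 21-ketone) | Cc1c(O)c(O)cc2c1CC[C@H]1[C@@]2(C)CC[C@@]2(C)[C@@H]3C[C@@H](C)C(=O)C[C@]3(C)CC[C@]12C | intermediate (not isolated)
3 | ring A perhydro 2,3,21-triol (8α-H; C2, C3, C4, C5, C10, C21 unassigned, epimer mixture) | CC1C(O)C(O)CC2C1CC[C@H]1[C@@]2(C)CC[C@@]2(C)[C@@H]3C[C@@H](C)C(O)C[C@]3(C)CC[C@]12C | intermediate
4 | ring A saturated 2,3,21-trione (C4, C5, C10 unassigned) | CC1C(=O)C(=O)CC2C1CC[C@H]1[C@@]2(C)CC[C@@]2(C)[C@@H]3C[C@@H](C)C(=O)C[C@]3(C)CC[C@]12C | intermediate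
5 | 2,3,21-tris(trimethylsilyloxy)-1,3,21(22)-triene (C5, C10 unassigned) | CC1=C(O[Si](C)(C)C)C(O[Si](C)(C)C)=CC2C1CC[C@H]1[C@@]2(C)CC[C@@]2(C)[C@@H]3C[C@@H](C)C(O[Si](C)(C)C)=C[C@]3(C)CC[C@]12C | intermediate
6 | dimethyl acetylenedicarboxylate | COC(=O)C#CC(=O)OC | starting material
7 | bicyclo[2.2.2]octadiene cycloadduct (C1 and C4 bridged by the diester alkene) | CC12C(O[Si](C)(C)C)=C(O[Si](C)(C)C)C(C(C(=O)OC)=C1C(=O)OC)C1C2CC[C@H]2[C@@]1(C)CC[C@@]1(C)[C@@H]3C[C@@H](C)C(O[Si](C)(C)C)=C[C@]3(C)CC[C@]21C | intermediate (not isolated)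
8 | BCDE 5(10)-ene 21-trimethylsilyl enol ether | C1C=C[C@]2(C)CC[C@@]3(C)[C@@H]4C[C@@H](C)C(O[Si](C)(C)C)=C[C@]4(C)CC[C@]3(C)[C@H]2C1 | intermediate (not isolated)
9 | BCDE 5(10)-en-21-one (8α-H, 9β-methyl) | C1C=C[C@]2(C)CC[C@@]3(C)[C@@H]4C[C@@H](C)C(=O)C[C@]4(C)CC[C@]3(C)[C@H]2C1 | intermediate
10 | BCDE 6-hydroxy-5(10)-en-21-one (C6 epimers) | OC1C=C[C@]2(C)CC[C@@]3(C)[C@@H]4C[C@@H](C)C(=O)C[C@]4(C)CC[C@]3(C)[C@H]2C1 | intermediate
11 | BCDE 5(10)-ene-6,21-dione (dienophile) | O=C1C=C[C@]2(C)CC[C@@]3(C)[C@@H]4C[C@@H](C)C(=O)C[C@]4(C)CC[C@]3(C)[C@H]2C1 | intermediate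
12 | 2-bromopentan-3-one (racemic) | CCC(=O)C(C)Br | starting material
13 | 3-oxopentan-2-yl formate | CCC(=O)C(C)OC=O | intermediate (not isolated)
14 | 2-hydroxypentan-3-one (racemic) | CCC(=O)C(C)O | intermediate
15 | potassium 3-enolate of tingenone | [K+].CC1=C([O-])C(=O)C=C2C1=CC=C1[C@@]2(C)CC[C@@]2(C)[C@@H]3C[C@@H](C)C(=O)C[C@]3(C)CC[C@]12C | intermediate (not isolated)
16 | 4'β-hydroxy-4'α-methyl-1'(10'),5',7'-triene-2',3',21'-trione | O=C1C(=O)C=C2C(=CC=C3[C@@]2(C)CC[C@@]2(C)[C@@H]4C[C@@H](C)C(=O)C[C@]4(C)CC[C@]32C)[C@@]1(C)O | intermediate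
17 | bis-hemiketal (2,5-dihydroxy-1,4-dioxane fused at C3'/C4'; new dioxane carbons unassigned) | CCC1(O)C(C)O[C@@]2(O)C(=O)C=C3C(=CC=C4[C@@]3(C)CC[C@@]3(C)[C@@H]5C[C@@H](C)C(=O)C[C@]5(C)CC[C@]43C)[C@@]2(C)O1 | intermediate (not isolated)
18 | dioxene hemiketal (ring oxygens 3'β,4'β; 3'α-OH; 4'α-methyl; methyl on the O3' carbon, ethyl on the O4' carbon) | CCC1=C(C)O[C@@]2(O)C(=O)C=C3C(=CC=C4[C@@]3(C)CC[C@@]3(C)[C@@H]5C[C@@H](C)C(=O)C[C@]5(C)CC[C@]43C)[C@@]2(C)O1 | intermediate
19 | 3'-O-triethylsilyl dioxene | CCC1=C(C)O[C@@]2(O[Si](CC)(CC)CC)C(=O)C=C3C(=CC=C4[C@@]3(C)CC[C@@]3(C)[C@@H]5C[C@@H](C)C(=O)C[C@]5(C)CC[C@]43C)[C@@]2(C)O1 | intermediate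
20 | 2,3-dibromo-2-ethyl-3-methyl-1,4-dioxane (C–Br centres unassigned) | CCC1(Br)C(C)(Br)O[C@@]2(O[Si](CC)(CC)CC)C(=O)C=C3C(=CC=C4[C@@]3(C)CC[C@@]3(C)[C@@H]5C[C@@H](C)C(=O)C[C@]5(C)CC[C@]43C)[C@@]2(C)O1 | intermediate (not isolated)
21 | quinoid-half diene: 3'α-triethylsilyloxy, 2-methylene on the O3' carbon, (Z)-ethylidene on the O4' carbon | C=C1O[C@@]2(O[Si](CC)(CC)CC)C(=O)C=C3C(=CC=C4[C@@]3(C)CC[C@@]3(C)[C@@H]5C[C@@H](C)C(=O)C[C@]5(C)CC[C@]43C)[C@@]2(C)O/C1=C\C | intermediate (key-step precursor)
22 | ring A cyclohexene cycloadduct (C4, C5, C10 unassigned) | CC1C2=C(CC3C1C(=O)C[C@H]1[C@@]3(C)CC[C@@]3(C)[C@@H]4C[C@@H](C)C(=O)C[C@]4(C)CC[C@]13C)O[C@@]1(O[Si](CC)(CC)CC)C(=O)C=C3C(=CC=C4[C@@]3(C)CC[C@@]3(C)[C@@H]5C[C@@H](C)C(=O)C[C@]5(C)CC[C@]43C)[C@@]1(C)O2 | intermediate (not isolated)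
23 | 3'-O-triethylsilyl dimer (C2–O–C3', C3–O–C4'; 8α-H) | Cc1c2c(cc3c1C(=O)C[C@H]1[C@@]3(C)CC[C@@]3(C)[C@@H]4C[C@@H](C)C(=O)C[C@]4(C)CC[C@]13C)O[C@@]1(O[Si](CC)(CC)CC)C(=O)C=C3C(=CC=C4[C@@]3(C)CC[C@@]3(C)[C@@H]5C[C@@H](C)C(=O)C[C@]5(C)CC[C@]43C)[C@@]1(C)O2 | intermediate (key-step product)
24 | CNP0106202.2 | Cc1c2c(cc3c1C(=O)C[C@H]1[C@@]3(C)CC[C@@]3(C)[C@@H]4C[C@@H](C)C(=O)C[C@]4(C)CC[C@]13C)O[C@@]1(O)C(=O)C=C3C(=CC=C4[C@@]3(C)CC[C@@]3(C)[C@@H]5C[C@@H](C)C(=O)C[C@]5(C)CC[C@]43C)[C@@]1(C)O2 | target

## Step count and risks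

Total step count: 13. Longest linear sequence: 8 steps (steps 1–6, 12, 13).

**Step 12.** The cycloaddition may be too slow at the neopentyl β-carbon C10, so that diene 21 oligomerises or hydrolyses before it is consumed. The fallback activates the dienophile and sets out from 11. Bromine in CH2Cl2 at 0 °C followed by Et3N converts 11, by way of the 5,10-dibromo ketone F1, into the 5-bromo-5(10)-en-6-one F2; α-bromo enones are markedly better dienophiles and obey the same regiochemistry. Cycloaddition with 21 (PhMe, 60 °C, or 10 kbar) gives the 5-bromo cycloadduct F3. DBU removes HBr to the 1,4-cyclohexadiene F4, and one equivalent of DDQ then gives 23, where the route is rejoined.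

**Step 8.** Oxygen transfer may go to C6 or C8 of the extended enolate, or the face at C4' may be poorly discriminated. The fallback oxidises a neutral enol ether instead and sets out from 1 and 12. K2CO3 in acetone alkylates the enol oxygen to tingenone 3-O-(3-oxopentan-2-yl) ether F5, which also locks the O3'–CH(CH3) bond. Shi epoxidation of the C3'=C4' enol ether (Oxone, fructose-derived ketone, buffered MeCN–dimethoxymethane–water) gives the 3',4'β-epoxy ether F6 under catalyst control of the face. F6 opens in the aqueous medium at C3' and closes onto the side-chain ketone to 17, which CSA dehydrates as in step 9 to 18, where the route is rejoined.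

**Step 11.** The dibromide may ionise with ring cleavage, or the diene may be lost on isolation. The fallback stores the diene as a bis-ketal and sets out from 19. NBS in MeOH with 2,6-lutidine gives the 2,3-dimethoxy-2-ethyl-3-methyl-1,4-dioxane F7. Me3SiOTf and i-Pr2NEt in CH2Cl2 at −20 °C then remove two molecules of methanol (ketal to enol ether elimination), if desired in the presence of 11, to give 21, where the route is rejoined.

## Further compounds

F1 | step 12 | BCDE 5,10-dibromo-6,21-dione (not isolated) | O=C1C(Br)C(Br)[C@]2(C)CC[C@@]3(C)[C@@H]4C[C@@H](C)C(=O)C[C@]4(C)CC[C@]3(C)[C@H]2C1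
F2 | step 12 | BCDE 5-bromo-5(10)-ene-6,21-dione | O=C1C(Br)=C[C@]2(C)CC[C@@]3(C)[C@@H]4C[C@@H](C)C(=O)C[C@]4(C)CC[C@]3(C)[C@H]2C1
F3 | step 12 | 5-bromo ring A cycloadduct | CC1C2=C(CC3C1(Br)C(=O)C[C@H]1[C@@]3(C)CC[C@@]3(C)[C@@H]4C[C@@H](C)C(=O)C[C@]4(C)CC[C@]13C)O[C@@]1(O[Si](CC)(CC)CC)C(=O)C=C3C(=CC=C4[C@@]3(C)CC[C@@]3(C)[C@@H]5C[C@@H](C)C(=O)C[C@]5(C)CC[C@]43C)[C@@]1(C)O2
F4 | step 12 | ring A 2,5(10)-cyclohexadiene | CC1C2=C(CC3=C1C(=O)C[C@H]1[C@@]3(C)CC[C@@]3(C)[C@@H]4C[C@@H](C)C(=O)C[C@]4(C)CC[C@]13C)O[C@@]1(O[Si](CC)(CC)CC)C(=O)C=C3C(=CC=C4[C@@]3(C)CC[C@@]3(C)[C@@H]5C[C@@H](C)C(=O)C[C@]5(C)CC[C@]43C)[C@@]1(C)O2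
F5 | step 8 | tingenone 3-O-(3-oxopentan-2-yl) ether | CC1=C(OC(C)C(=O)CC)C(=O)C=C2C1=CC=C1[C@@]2(C)CC[C@@]2(C)[C@@H]3C[C@@H](C)C(=O)C[C@]3(C)CC[C@]12C
F6 | step 8 | 3',4'β-epoxy ether of F5 (not isolated) | CCC(=O)C(C)O[C@@]12O[C@]1(C)C(=CC=C1[C@@]3(C)CC[C@@]4(C)[C@@H]5C[C@@H](C)C(=O)C[C@]5(C)CC[C@]14C)C3=CC2=O
F7 | step 11 | 3'-O-triethylsilyl 2,3-dimethoxy-2-ethyl-3-methyl-1,4-dioxane | CCC1(OC)C(C)(OC)O[C@@]2(O[Si](CC)(CC)CC)C(=O)C=C3C(=CC=C4[C@@]3(C)CC[C@@]3(C)[C@@H]5C[C@@H](C)C(=O)C[C@]5(C)CC[C@]43C)[C@@]2(C)O1
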